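The 2,2-dimethyl-2H-pyran ring is opened at C4–C4a and O1–C2, which leads back to a phenol and prenal. The key step, a domino Knoevenagel/oxa-6π electrocyclisation (formal [3+3] annulation), makes both bonds in one operation. It exploits the benzene ring's O1–C8a–C4a unit, a phenolic oxygen and its ortho carbon, as an O,C-bis-nucleophile. The precursor is a pentasubstituted acylphloroglucinol whose future C8 carries a methyl ester, so the only aromatic C–H lies between the C5 methoxy group and the hydroxyl para to the ketone: regiochemistry is fixed by the substrate. The ester, which also keeps the early intermediates symmetric, is finally removed by hydrolysis and decarboxylation.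

Key step: step 3

Remark: the target is achiral, so no stereocentre has to be set; every selectivity question in the route is one of regiochemistry or chemoselectivity.

Step 1
Reactants: 1 methyl 2,4,6-trihydroxybenzoate
Product: 2 methyl 2,6-dihydroxy-4-methoxybenzoate
Conditions: Me2SO4 (1.05 equiv), K2CO3 (1.1 equiv), acetone, 0 °C to rt
Reagents that add atoms: dimethyl sulfate COS(=O)(=O)OC
Why: Williamson O-methylation; the 4-OH is para to the ester and is the only hydroxyl not hydrogen-bonded to it, so it is the most acidic and most nucleophilic and one equivalent of dimethyl sulfate should stop at the 4-methyl ether.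

Step 2
Reactants: 2 methyl 2,6-dihydroxy-4-methoxybenzoate; 3 4-methoxyphenylacetic acid
Product: 4 methyl 2,6-dihydroxy-4-methoxy-3-[2-(4-methoxyphenyl)acetyl]benzoate
Conditions: BF3·OEt2 (neat, as solvent), 85 °C; aq. NaOAc work-up
Reagents that add atoms: none
Why: Friedel–Crafts C-acylation of a phloroglucinol-type ring by an arylacetic acid in BF3 etherate (the standard deoxybenzoin synthesis); C3 and C5 of 2 are equivalent by symmetry, so only one regioisomer can form, and the new ketone deactivates the ring against a second acylation.

Step 3
Reactants: 4 methyl 2,6-dihydroxy-4-methoxy-3-[2-(4-methoxyphenyl)acetyl]benzoate; 5 3-methylbut-2-enal (prenal, 2.5 equiv)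
Product: 7 methyl 7-hydroxy-5-methoxy-6-[2-(4-methoxyphenyl)acetyl]-2,2-dimethyl-2H-chromene-8-carboxylate, via ortho-quinone methide 6 (not isolated)
Conditions: ethylenediammonium diacetate (EDDA, 20 mol %), xylene, 140 °C
Reagents that add atoms: none
Why: Ethylenediamine from the catalyst condenses with prenal 5 to an iminium ion, which phenol 4 attacks through its only unsubstituted ring carbon (C5, between the 6-OH and the 4-OMe) to form the aryl C–CH bond; loss of the amine gives the 1-oxatriene (ortho-quinone methide) 6, and thermal disrotatory oxa-6π electrocyclisation then forms the O–CMe2 bond. The closest known reaction type is the domino Knoevenagel (aldol-type) condensation/oxa-6π electrocyclisation of phenols with enals, the formal [3+3] 2H-chromene annulation established for resorcinols and acylphloroglucinols. The single ring closed is the six-membered 2H-pyran, closed pericyclically (6π electrocyclic, formally 6-endo at the dimethyl-substituted diene terminus), which restores the aromatic sextet and should make the sequence irreversible. No stereocentre is created. The step needs regioselectivity for the carbon between the methoxy group and the hydroxyl para to the ketone, and for cyclisation through that hydroxyl: the methyl ester at C1 blocks the otherwise preferred carbon between the two hydroxyls, leaving one aromatic C–H with a single neighbouring OH, so no regioisomer can form. Chemoselectivity over the ketone's benzylic CH2 rests on its much lower acidity compared with the phenol, which reacts as its ammonium phenoxide.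

Step 4
Reactants: 7 methyl 7-hydroxy-5-methoxy-6-[2-(4-methoxyphenyl)acetyl]-2,2-dimethyl-2H-chromene-8-carboxylate
Product: 9 1-(7-hydroxy-5-methoxy-2,2-dimethyl-2H-chromen-6-yl)-2-(4-methoxyphenyl)ethan-1-one, via carboxylic acid 8 (not isolated)
Conditions: KOH (6 equiv), EtOH/H2O 2:1, reflux, N2; then 1 M HCl to pH 4, 50 °C
Reagents that add atoms: none
Why: Saponification of the salicylate-type ester followed by protodecarboxylation (ipso-protonation, loss of CO2) of the electron-rich acid 8, whose carboxyl-bearing carbon lies ortho to two oxygens and para to a third; the chromene and the phenoxide-deactivated ketone should tolerate the alkali.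

Compound list
1 | methyl 2,4,6-trihydroxybenzoate | COC(=O)c1c(O)cc(O)cc1O | starting material
2 | methyl 2,6-dihydroxy-4-methoxybenzoate | COC(=O)c1c(O)cc(OC)cc1O | intermediate
3 | 4-methoxyphenylacetic acid | COc1ccc(CC(=O)O)cc1 | starting material
4 | methyl 2,6-dihydroxy-4-methoxy-3-[2-(4-methoxyphenyl)acetyl]benzoate | COC(=O)c1c(O)cc(OC)c(C(=O)Cc2ccc(OC)cc2)c1O | intermediate
5 | 3-methylbut-2-enal (prenal) | CC(C)=CC=O | starting material
6 | ortho-quinone methide (1-oxatriene): methyl 2-hydroxy-4-methoxy-3-[2-(4-methoxyphenyl)acetyl]-5-[(Z)-3-methylbut-2-en-1-ylidene]-6-oxocyclohexa-1,3-diene-1-carboxylate | COC(=O)C1=C(O)C(C(=O)Cc2ccc(OC)cc2)=C(OC)/C(=C/C=C(C)C)C1=O | intermediate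
7 | methyl 7-hydroxy-5-methoxy-6-[2-(4-methoxyphenyl)acetyl]-2,2-dimethyl-2H-chromene-8-carboxylate | COc1ccc(CC(=O)c2c(O)c(C(=O)OC)c3c(c2OC)C=CC(C)(C)O3)cc1 | intermediate
8 | 7-hydroxy-5-methoxy-6-[2-(4-methoxyphenyl)acetyl]-2,2-dimethyl-2H-chromene-8-carboxylic acid | COc1ccc(CC(=O)c2c(O)c(C(=O)O)c3c(c2OC)C=CC(C)(C)O3)cc1 | intermediate
9 | 1-(7-hydroxy-5-methoxy-2,2-dimethyl-2H-chromen-6-yl)-2-(4-methoxyphenyl)ethan-1-one | COc1ccc(CC(=O)c2c(O)cc3c(c2OC)C=CC(C)(C)O3)cc1 | target

Total step count: 4
Longest linear sequence: 4 steps (1 → 2 → 4 → 7 → 9)

Steps most likely to fail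

Step 3 (key step). The doubly hydrogen-bonded, acyl- and ester-deactivated phenol may attack the iminium ion too slowly. Self-condensation of prenal, or condensation at the benzylic methylene followed by oxa-Michael closure to an isoflavanone, could then outrun the annulation. The fallback sets out from 4 and makes the C–C bond formation intramolecular. O-Alkylation of the less hindered 6-OH (para to the ketone) with 3-chloro-3-methylbut-1-yne (K2CO3, KI, CuI cat., acetone, 60 °C) should give the aryl propargyl ether methyl 2-hydroxy-4-methoxy-3-[2-(4-methoxyphenyl)acetyl]-6-[(2-methylbut-3-yn-2-yl)oxy]benzoate F1. Heating F1 in xylene or N,N-diethylaniline (140–180 °C) should then trigger propargyl Claisen rearrangement to the only free ortho carbon, a 1,5-hydrogen shift and oxa-6π electrocyclisation. This comes back to the route at 7.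

Step 2. Intermolecular C-acylation of the ester-deactivated ring may stall at O-acylation or at low conversion. The fallback sets out from 2 and separates the two events. O-Acylation with 4-methoxyphenylacetyl chloride (pyridine, CH2Cl2, 0 °C) should give the aryl ester methyl 2-hydroxy-4-methoxy-6-{[2-(4-methoxyphenyl)acetyl]oxy}benzoate F2. Fries rearrangement of F2 (TiCl4, 1,2-dichloroethane, 60 °C) should then move the acyl group onto the ring; both free ring positions lead to the same compound by symmetry. This comes back to the route at 4.

Step 4. Hydroxide may attack the di-ortho-substituted ester carbonyl only slowly, so that retro-Claisen cleavage of the aryl ketone competes under prolonged heating in alkali. The fallback sets out from 7 and avoids hydroxide. Lithium propane-1-thiolate (n-PrSLi, DMPU, rt) should cleave the ester by SN2 attack at its O-methyl group to give the lithium salt of acid 8. Acidification with AcOH and warming to 50 °C should then decarboxylate it, coming back to the route at 9. No new compound is made on this path.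

Further compounds
F1 | step 3 | methyl 2-hydroxy-4-methoxy-3-[2-(4-methoxyphenyl)acetyl]-6-[(2-methylbut-3-yn-2-yl)oxy]benzoate | COC(=O)c1c(OC(C)(C)C#C)cc(OC)c(C(=O)Cc2ccc(OC)cc2)c1O
F2 | step 2 | methyl 2-hydroxy-4-methoxy-6-{[2-(4-methoxyphenyl)acetyl]oxy}benzoate | COC(=O)c1c(O)cc(OC)cc1OC(=O)Cc1ccc(OC)cc1
F0 | step 4 | none | none
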